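Slowness is what I read at the end of Sunday's run, and I reckon from it where target stops falling in the four new flasks.

the same everywhere: substrate 0.050 M
- Friday's: partner 0.037 M; protic impurity 5 mM; temperature −10 °C; run made earlier
- Sunday's: partner 0.056 M; protic impurity 5 mM; temperature 32 °C; run made earlier
- green: partner 0.0750 M; protic impurity 5.00 mM; temperature 45 °C; time 5.0 d
- teal: partner 0.0750 M; protic impurity 5.00 mM; temperature 20 °C; time 5.0 d
- red: partner 0.0750 M; protic impurity 5.00 mM; temperature 70 °C; time 5.0 d
- violet: partner 0.0750 M; protic impurity 5.00 mM; temperature −5 °C; time 5.0 d

- Friday's (time / d: target / %, substrate / %): 6.00: 2.5, 86.1; 12.0: 9.4, 74.4; 20.0: 18.6, 65.3; 25.0: 24.1, 62.2; 30.0: 28.9, 59.7; 40.0: 36.9, 54.0; 50.0: 42.0, 51.0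
- Sunday's (time / d: target / %, substrate / %): 0.833: 64.1, 34.0; 1.67: 75.4, 19.8; 2.50: 80.1, 15.6; 3.00: 80.9, 12.9; 4.00: 82.7, 11.3; 5.00: 83.3, 9.6; 6.00: 83.6, 8.7

(readings scatter by 0.5 percentage points)

- the flask that comes out highest in amount of target, in percent of the substrate charged, or "all alike" when all lie within 1.5 percentage points (green / teal / red / violet / all alike)
- target at the end, in percent of the substrate charged, green
- target at the end, in percent of the substrate charged, teal
- target at the end, in percent of the substrate charged, red
- target at the end, in percent of the substrate charged, violet



In Sunday's run the logarithm of substrate falls at 0.646 d⁻¹ between 0.833 d and 1.67 d, but at 0.131 d⁻¹ between 4.00 d and 6.00 d, slower. Substrate meets partner at a rate k·A·B, with k the rate constant and A and B the concentrations. Over a short stretch the decay is therefore pseudo-first-order, and its slope divided by the partner present should stay constant.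

So I need the partner present, and I get it from a budget. I suppose that one partner goes to each protic impurity, one to each substrate converted and one to each target lost. Counted in shares of the substrate charge, the partner surplus σ is partner less impurity less substrate, over substrate. Partner left, b, is then σ plus substrate left, x, less the part m missing from target plus substrate, with m counted as target lost.

Sunday's σ is 2.00%, and b averages 25.6% over the early stretch and 5.15% over the late one. Slope over b, early against late, reads 0.996, with the scatter of the readings on it. With m left out of the budget the same ratio reads 2.05. I therefore keep the budget, lost target included.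

The four new flasks are charged alike, and their partner surplus σ, partner less impurity less substrate over substrate, is 40.0%. With no intermediate standing between substrate and target, the budget says that target equals F = 60.0%, less twice x, plus b. Partner is then the limiting reagent of the loss, and when b reaches nil the target stops falling.

The forecast puts teal highest at 91%, with 76% for green, 6% for red and 10% for violet. Its ground at the hot end is “Green and especially red lose target, though these are the least certain”. My F, the target with x and b both nil, stands above its red figure, and there we differ.

The flasks end at 66.0% in green, 86.5% in teal, 59.3% in red and 13.5% in violet, so teal stands highest.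

    substrate + partner → intermediate + released group (k = 2.00 × 10⁻⁴ M⁻¹ s⁻¹, Ea = 63.0 kJ mol⁻¹)
    intermediate → target (k = 7.40 × 10⁻⁵ s⁻¹, Ea = 95.0 kJ mol⁻¹)
    partner + target → over-reaction product (k = 8.20 × 10⁻⁶ M⁻¹ s⁻¹, Ea = 80.0 kJ mol⁻¹)
    partner + protic impurity → quenched reagent (k = 0.00170 M⁻¹ s⁻¹, Ea = 53.0 kJ mol⁻¹)
    (constants at 20 °C)

Red ends with 0% of its partner charge and 0.358% of its substrate, and F less twice that substrate gives 59.3% against the 59.3% it holds. Teal, left until 50.0 d, has 0% of its substrate and 6.29% of its partner charge. F plus that partner, in shares of the substrate charge, gives 69.4%, and teal then holds 69.4%.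

The numbers in the tables are simulated from invented constants; scatter was added.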